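**Retrosynthetic overview**
- Feature: in the lactone ring (O–C9'(=O)–C8'–C8–C9) the beta carbon C8 carries two CH2 groups, the ring OCH2 (C9) and the benzylic C7 of ring A; with C8 they make up an oxetan-3-yl group on the alpha carbon C8'.
- Last disconnection: the C7–aryl bond to ring A, by nickel-catalysed reductive coupling of a C7 bromide with benzyl-protected 4-bromo-2-methoxyphenol, followed by global hydrogenolysis.
- Key disconnection: the lactone O–C9 bond, by acid-catalysed attack of the C9' carboxyl on one oxetane CH2; this sets C8 and frees the other arm as C7–OH.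
- C8' and the C8'–C7' bond come from an Evans alkylation of an N-(oxetan-3-ylacetyl)oxazolidinone with the ring B benzyl bromide (from 5-hydroxyvanillin); the oxetanylacetyl unit comes from oxetan-3-one by Horner–Wadsworth–Emmons olefination and hydrogenation.
- Ring order: rings A and B and the oxetane are bought; the gamma-lactone is the only ring formed, at the key step, at the expense of the oxetane.

Key step: step 10

Remark: lignan locants are used (C7, C8, C9 for the ring A half; C7', C8', C9' for the ring B half, C9' being the lactone carbonyl); the target is the (8R,8'R) trans lactone.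

**Route**

Step 1
Reactants: 1 (R)-4-benzyloxazolidin-2-one; 2 bromoacetyl bromide
Product: 4 (R)-4-benzyl-3-(2-bromoacetyl)oxazolidin-2-one, via lithium oxazolidinide 3 (not isolated)
Conditions: n-BuLi (1.05 equiv), THF, −78 °C; then 2, −78 to 0 °C
Reagents that add atoms: none
Why: N-acylation of the lithiated oxazolidinone by the acyl bromide is the standard preparation of Evans imides, and at −78 °C the acyl carbon reacts far faster than the CH2Br carbon.

Step 2
Reactants: 4 (R)-4-benzyl-3-(2-bromoacetyl)oxazolidin-2-one; 5 triethyl phosphite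
Product: 6 (R)-4-benzyl-3-[2-(diethoxyphosphoryl)acetyl]oxazolidin-2-one
Conditions: 5 (2 equiv), toluene, 100 °C, bromoethane distilled off
Reagents that add atoms: none
Why: Michaelis–Arbuzov reaction, in which the phosphite displaces the activated primary bromide and the released bromide dealkylates the phosphonium ion, the usual route to imide phosphonates of this kind.

Step 3
Reactants: 6 (R)-4-benzyl-3-[2-(diethoxyphosphoryl)acetyl]oxazolidin-2-one; 7 oxetan-3-one
Product: 9 (R)-4-benzyl-3-[2-(oxetan-3-ylidene)acetyl]oxazolidin-2-one, via sodium phosphonate carbanion 8 (not isolated)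
Conditions: NaH (1.05 equiv), THF, 0 °C; then 7, 0 °C to rt
Reagents that add atoms: none
Why: Horner–Wadsworth–Emmons olefination of a strained, electrophilic ketone with a stabilized phosphonate anion, with no alkene geometry to control because the two ring CH2 groups are identical.

Step 4
Reactants: 9 (R)-4-benzyl-3-[2-(oxetan-3-ylidene)acetyl]oxazolidin-2-one
Product: 10 (R)-4-benzyl-3-[2-(oxetan-3-yl)acetyl]oxazolidin-2-one
Conditions: H2 (1 atm), 10% Pd/C, EtOAc, rt
Reagents that add atoms: none
Why: Heterogeneous hydrogenation of an electron-poor trisubstituted alkene, routine for oxetan-3-ylidene acetates, leaves the oxetane C–O bonds and the C-benzyl group of the auxiliary intact and creates no stereocentre because the two oxetane arms are identical.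

Step 5
Reactants: 11 5-hydroxyvanillin (3,4-dihydroxy-5-methoxybenzaldehyde)
Product: 12 3,4-bis(benzyloxy)-5-methoxybenzaldehyde
Conditions: BnBr (2.4 equiv), K2CO3 (3 equiv), DMF, 60 °C
Reagents that add atoms: benzyl bromide, BrCc1ccccc1
Why: Williamson ether synthesis on both phenols gives benzyl ethers that withstand the base, acid, phosphine and nickel chemistry ahead and leave together in the last step.

Step 6
Reactants: 12 3,4-bis(benzyloxy)-5-methoxybenzaldehyde
Product: 13 [3,4-bis(benzyloxy)-5-methoxyphenyl]methanol
Conditions: NaBH4, MeOH/THF, 0 °C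
Reagents that add atoms: none
Why: Borohydride reduction of the aryl aldehyde to the benzylic alcohol.

Step 7
Reactants: 13 [3,4-bis(benzyloxy)-5-methoxyphenyl]methanol
Product: 14 1,2-bis(benzyloxy)-5-(bromomethyl)-3-methoxybenzene
Conditions: PBr3 (0.4 equiv), CH2Cl2, 0 °C; used without storage
Reagents that add atoms: phosphorus tribromide, BrP(Br)Br
Why: Conversion of an electron-rich benzylic alcohol into its bromide by bromide displacement of the phosphite ester formed with PBr3, at a temperature that leaves the aryl benzyl ethers alone.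

Step 8
Reactants: 10 (R)-4-benzyl-3-[2-(oxetan-3-yl)acetyl]oxazolidin-2-one; 14 1,2-bis(benzyloxy)-5-(bromomethyl)-3-methoxybenzene
Product: 16 (R)-4-benzyl-3-[(2R)-3-[3,4-bis(benzyloxy)-5-methoxyphenyl]-2-(oxetan-3-yl)propanoyl]oxazolidin-2-one, via sodium Z-enolate 15 (not isolated)
Conditions: NaN(SiMe3)2 (1.05 equiv), THF, −78 °C; then 14 (1.4 equiv), −78 to −30 °C
Reagents that add atoms: none
Why: Evans asymmetric alkylation, in which the sodium-chelated Z enolate is shielded on one face by the C4 benzyl group of the (R)-auxiliary, so the benzylic bromide adds to the open face and forms the C8'–C7' bond with C8' in the R configuration, as is known for beta-branched acyl imides and electron-rich benzyl bromides.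

Step 9
Reactants: 16 (R)-4-benzyl-3-[(2R)-3-[3,4-bis(benzyloxy)-5-methoxyphenyl]-2-(oxetan-3-yl)propanoyl]oxazolidin-2-one
Product: 18 (2R)-3-[3,4-bis(benzyloxy)-5-methoxyphenyl]-2-(oxetan-3-yl)propanoic acid, via lithium peroxycarboxylate 17 (not isolated)
Conditions: LiOH·H2O (2 equiv), 30% H2O2 (4 equiv), THF/H2O (3:1), 0 °C; aq Na2SO3; CH2Cl2 wash (recovers 1); dilute HCl to pH 4 at 0 °C, EtOAc; used at once
Reagents that add atoms: hydrogen peroxide, OO
Why: Evans cleavage, in which lithium hydroperoxide attacks the exocyclic imide carbonyl and sulfite reduces the peroxy acid, never removes the alpha proton, so C8' keeps its configuration, and the oxetane is inert to the basic medium while the acid is liberated cold because oxetanyl acids ring-expand on standing.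

Step 10
Reactants: 18 (2R)-3-[3,4-bis(benzyloxy)-5-methoxyphenyl]-2-(oxetan-3-yl)propanoic acid
Product: 20 (3R,4S)-3-[3,4-bis(benzyloxy)-5-methoxybenzyl]-4-(hydroxymethyl)dihydrofuran-2(3H)-one, via cis lactone 19 (not isolated)
Conditions: CSA (10 mol%), toluene (0.05 M), rt, then 60 °C
Reagents that add atoms: none
Why: Protonation of the oxetane oxygen by CSA makes both ring CH2 groups electrophilic, and the carbonyl oxygen of the C9' carboxyl displaces the oxetane oxygen from one of them in an SN2 step driven by release of four-ring strain, which forms the O–C9 bond and frees the other arm as the C7 hydroxymethyl group. The closest known reaction type is the acid-induced isomerization of oxetanyl carboxylic acids to hydroxy lactones, a member of the acid-catalysed intramolecular openings of 3-substituted oxetanes. The gamma-lactone closes in the 5-exo-tet mode. The new stereocentre C8 is controlled by C8': the two CH2 groups are diastereotopic, and the transition state in which the arm that stays behind lies anti to the ring B benzyl group across the forming ring is the less crowded one. Cis lactone 19, formed when the other CH2 is attacked, is carried forward because its free CH2OH can accept the acyl group (translactonization through a bicyclic ortho acid), which swaps the roles of the two arms and turns it into the more stable trans lactone 20, while C8' is never enolized under acid and stays R. The step needs selection between the two oxetane CH2 groups, secured as just described by C8' both kinetically and thermodynamically, and it needs the carboxyl to beat the electron-rich ring B (a 6-exo Friedel–Crafts opening), which the better placed oxygen nucleophile, a mild Brønsted acid in place of a Lewis acid and high dilution should ensure.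

Step 11
Reactants: 20 (3R,4S)-3-[3,4-bis(benzyloxy)-5-methoxybenzyl]-4-(hydroxymethyl)dihydrofuran-2(3H)-one
Product: 21 (3R,4R)-3-[3,4-bis(benzyloxy)-5-methoxybenzyl]-4-(bromomethyl)dihydrofuran-2(3H)-one
Conditions: CBr4 (1.3 equiv), PPh3 (1.4 equiv), CH2Cl2, 0 °C to rt
Reagents that add atoms: carbon tetrabromide, BrC(Br)(Br)Br
Why: Appel reaction, in which the primary alcohol is activated as an alkoxyphosphonium ion and displaced by bromide at the non-stereogenic C7 under neutral conditions that leave the lactone and C8' untouched.

Step 12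
Reactants: 22 4-bromo-2-methoxyphenol
Product: 23 1-(benzyloxy)-4-bromo-2-methoxybenzene
Conditions: BnBr (1.2 equiv), K2CO3 (1.5 equiv), acetone, reflux
Reagents that add atoms: benzyl bromide, BrCc1ccccc1
Why: Williamson ether synthesis masks the phenol so that no acidic OH interferes with the reductive coupling and all three phenols are released together at the end.

Step 13
Reactants: 21 (3R,4R)-3-[3,4-bis(benzyloxy)-5-methoxybenzyl]-4-(bromomethyl)dihydrofuran-2(3H)-one; 23 1-(benzyloxy)-4-bromo-2-methoxybenzene
Product: 24 (3R,4R)-4-[4-(benzyloxy)-3-methoxybenzyl]-3-[3,4-bis(benzyloxy)-5-methoxybenzyl]dihydrofuran-2(3H)-one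
Conditions: NiBr2(dme) (10 mol%), 4,4'-di-tert-butyl-2,2'-bipyridine (10 mol%), NaI (0.25 equiv), pyridine (10 mol%), Zn dust (2 equiv), 23 (1.5 equiv), DMPU, 60 °C
Reagents that add atoms: none
Why: Nickel-catalysed reductive cross-electrophile coupling of an aryl bromide with a primary alkyl bromide, in which zerovalent nickel inserts into the C–Br bond of 23, the C7 radical generated from 21 (by way of the iodide formed with NaI) is captured at nickel and reductive elimination forms the C7–aryl bond, while C8 and C8' are spectators and the lactone is inert to zinc.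

Step 14
Reactants: 24 (3R,4R)-4-[4-(benzyloxy)-3-methoxybenzyl]-3-[3,4-bis(benzyloxy)-5-methoxybenzyl]dihydrofuran-2(3H)-one
Product: 25 (−)-thujaplicatin, (3R,4R)-3-(3,4-dihydroxy-5-methoxybenzyl)-4-(4-hydroxy-3-methoxybenzyl)dihydrofuran-2(3H)-one
Conditions: H2 (1 atm), 10% Pd/C, EtOAc/MeOH, rt, work-up under argon
Reagents that add atoms: none
Why: Hydrogenolysis of the three benzyl aryl ethers over palladium does not touch the unactivated benzylic C–C bonds at C7 and C7' or the lactone, so the (8R,8'R) trans lactone is delivered with both stereocentres unchanged.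

**Compound list**

1 | (R)-4-benzyloxazolidin-2-one | O=C1N[C@H](Cc2ccccc2)CO1 | starting material
2 | bromoacetyl bromide | BrCC(Br)=O | starting material
3 | lithium (R)-4-benzyl-2-oxooxazolidin-3-ide | [Li+].O=C1[N-][C@H](Cc2ccccc2)CO1 | intermediate (not isolated)
4 | (R)-4-benzyl-3-(2-bromoacetyl)oxazolidin-2-one | O=C(CBr)N1C(=O)OC[C@H]1Cc1ccccc1 | intermediate
5 | triethyl phosphite | CCOP(OCC)OCC | starting material
6 | (R)-4-benzyl-3-[2-(diethoxyphosphoryl)acetyl]oxazolidin-2-one | CCOP(=O)(OCC)CC(=O)N1C(=O)OC[C@H]1Cc1ccccc1 | intermediate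
7 | oxetan-3-one | O=C1COC1 | starting material
8 | sodium salt of 6, deprotonated at the carbon between P and C=O | [Na+].CCOP(=O)(OCC)[CH-]C(=O)N1C(=O)OC[C@H]1Cc1ccccc1 | intermediate (not isolated)
9 | (R)-4-benzyl-3-[2-(oxetan-3-ylidene)acetyl]oxazolidin-2-one | O=C(C=C1COC1)N1C(=O)OC[C@H]1Cc1ccccc1 | intermediate
10 | (R)-4-benzyl-3-[2-(oxetan-3-yl)acetyl]oxazolidin-2-one | O=C(CC1COC1)N1C(=O)OC[C@H]1Cc1ccccc1 | intermediate
11 | 5-hydroxyvanillin (3,4-dihydroxy-5-methoxybenzaldehyde) | COc1cc(C=O)cc(O)c1O | starting material
12 | 3,4-bis(benzyloxy)-5-methoxybenzaldehyde | COc1cc(C=O)cc(OCc2ccccc2)c1OCc1ccccc1 | intermediate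
13 | [3,4-bis(benzyloxy)-5-methoxyphenyl]methanol | COc1cc(CO)cc(OCc2ccccc2)c1OCc1ccccc1 | intermediate
14 | 1,2-bis(benzyloxy)-5-(bromomethyl)-3-methoxybenzene | COc1cc(CBr)cc(OCc2ccccc2)c1OCc1ccccc1 | intermediate
15 | sodium (Z)-1-[(R)-4-benzyl-2-oxooxazolidin-3-yl]-2-(oxetan-3-yl)ethen-1-olate | [Na+].[O-]/C(=C\C1COC1)N1C(=O)OC[C@H]1Cc1ccccc1 | intermediate (not isolated)
16 | (R)-4-benzyl-3-[(2R)-3-[3,4-bis(benzyloxy)-5-methoxyphenyl]-2-(oxetan-3-yl)propanoyl]oxazolidin-2-one | O=C([C@H](Cc1cc(OCc2ccccc2)c(OCc2ccccc2)c(OC)c1)C1COC1)N1C(=O)OC[C@H]1Cc1ccccc1 | intermediate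
17 | lithium (2R)-3-[3,4-bis(benzyloxy)-5-methoxyphenyl]-2-(oxetan-3-yl)propaneperoxoate | [Li+].[O-]OC(=O)[C@H](Cc1cc(OCc2ccccc2)c(OCc2ccccc2)c(OC)c1)C1COC1 | intermediate (not isolated)
18 | (2R)-3-[3,4-bis(benzyloxy)-5-methoxyphenyl]-2-(oxetan-3-yl)propanoic acid | OC(=O)[C@H](Cc1cc(OCc2ccccc2)c(OCc2ccccc2)c(OC)c1)C1COC1 | intermediate
19 | (3R,4R)-3-[3,4-bis(benzyloxy)-5-methoxybenzyl]-4-(hydroxymethyl)dihydrofuran-2(3H)-one (cis lactone) | OC[C@@H]1COC(=O)[C@@H]1Cc1cc(OCc2ccccc2)c(OCc2ccccc2)c(OC)c1 | intermediate (not isolated)
20 | (3R,4S)-3-[3,4-bis(benzyloxy)-5-methoxybenzyl]-4-(hydroxymethyl)dihydrofuran-2(3H)-one (trans lactone) | OC[C@H]1COC(=O)[C@@H]1Cc1cc(OCc2ccccc2)c(OCc2ccccc2)c(OC)c1 | intermediate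
21 | (3R,4R)-3-[3,4-bis(benzyloxy)-5-methoxybenzyl]-4-(bromomethyl)dihydrofuran-2(3H)-one | BrC[C@H]1COC(=O)[C@@H]1Cc1cc(OCc2ccccc2)c(OCc2ccccc2)c(OC)c1 | intermediate
22 | 4-bromo-2-methoxyphenol | COc1cc(Br)ccc1O | starting material
23 | 1-(benzyloxy)-4-bromo-2-methoxybenzene | COc1cc(Br)ccc1OCc1ccccc1 | intermediate
24 | (3R,4R)-4-[4-(benzyloxy)-3-methoxybenzyl]-3-[3,4-bis(benzyloxy)-5-methoxybenzyl]dihydrofuran-2(3H)-one | COc1cc(C[C@H]2COC(=O)[C@@H]2Cc2cc(OCc3ccccc3)c(OCc3ccccc3)c(OC)c2)ccc1OCc1ccccc1 | intermediate
25 | (−)-thujaplicatin | COc1cc(C[C@H]2COC(=O)[C@@H]2Cc2cc(O)c(O)c(OC)c2)ccc1O | target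

**Step count**

Total: 14 steps. Longest linear sequence: 10 steps (steps 1, 2, 3, 4, 8, 9, 10, 11, 13, 14).

**Steps most likely to fail**

Step 10 (key step). The carboxyl may attack the other diastereotopic CH2 group to a significant extent while acyl transfer between the two arms is too slow under acid to correct it, so that cis lactone 19 persists beside 20. The fallback sets out from 19 (as its mixture with 20). Saponification with NaOH in THF/H2O at 0 °C gives sodium (2R)-2-[3,4-bis(benzyloxy)-5-methoxybenzyl]-4-hydroxy-3-(hydroxymethyl)butanoate F1. In F1, C8 carries two identical CH2OH arms and is no longer a stereocentre, so both lactones converge. Acidification with HCl, equilibration in warm aqueous acid and final closure with TsOH in toluene under azeotropic drying should re-form the lactone under thermodynamic control, returning to the route at 20. This replaces strain-driven kinetic selection by equilibration of a hydroxy acid; C8' is not endangered because hydroxide adds to the lactone carbonyl far faster than it removes the alpha proton.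

Step 13. The C7 radical may be lost to reduction, homocoupling or beta-hydride elimination at nickel faster than the electron-rich aryl bromide enters the cycle, so that cross-selectivity between the two electrophiles breaks down. The fallback sets out from 21. Zinc insertion (Zn dust, catalytic I2, DMA, 70 °C) gives {[(3R,4R)-4-[3,4-bis(benzyloxy)-5-methoxybenzyl]-5-oxotetrahydrofuran-3-yl]methyl}zinc bromide F2. Negishi coupling of F2 with 23 (Pd(OAc)2, SPhos, THF/DMA, rt to 50 °C) returns to the route at 24. Formation of the organometallic is thereby separated from the C–C bond formation, and lactones are tolerated by alkylzinc halides.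

Step 9. Hydroperoxide may add to the ring carbamate carbonyl of the crowded, alpha-branched imide instead of the exocyclic carbonyl, opening the auxiliary. The fallback sets out from 16. Reductive removal of the auxiliary with LiBH4 (1 equiv H2O, Et2O, 0 °C) gives (2R)-3-[3,4-bis(benzyloxy)-5-methoxyphenyl]-2-(oxetan-3-yl)propan-1-ol F3 together with recovered 1. Oxidation of F3 with TEMPO (cat.), NaClO2 and NaOCl (cat.) in MeCN/phosphate buffer (pH 6.7, 35 °C) gives the carboxylate, and cold acidification returns to the route at 18.

**Further compounds**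

F1 | step 10 | sodium (2R)-2-[3,4-bis(benzyloxy)-5-methoxybenzyl]-4-hydroxy-3-(hydroxymethyl)butanoate | [Na+].[O-]C(=O)[C@H](Cc1cc(OCc2ccccc2)c(OCc2ccccc2)c(OC)c1)C(CO)CO
F2 | step 13 | {[(3R,4R)-4-[3,4-bis(benzyloxy)-5-methoxybenzyl]-5-oxotetrahydrofuran-3-yl]methyl}zinc bromide | Br[Zn]C[C@H]1COC(=O)[C@@H]1Cc1cc(OCc2ccccc2)c(OCc2ccccc2)c(OC)c1
F3 | step 9 | (2R)-3-[3,4-bis(benzyloxy)-5-methoxyphenyl]-2-(oxetan-3-yl)propan-1-ol | OC[C@H](Cc1cc(OCc2ccccc2)c(OCc2ccccc2)c(OC)c1)C1COC1
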